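The runs were generated by integration with constants of no real substance; scatter was added.

Answer 4 questions about 5 flasks.

1. the flasks put in order of amount of target, in percent of the substrate charged, best first, at 1.0 h (delta / beta / alpha / theta / zeta)
2. the same order at 6.0 min (delta / beta / alpha / theta / zeta)
3. the amount of target, in percent of the substrate charged of the flask you put first, at 1.0 h
4. the amount of target, in percent of the substrate charged of the flask you put last, at 1.0 h

the same everywhere: gas 10 mM (held)

| charge | substrate | initiator | remark | time |
|---|---|---|---|---|
| spring | 20 mM | 1.5 mol% | run made earlier |  |
| delta | 40 mM | 1 mol% |  | 1.0 h |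
| beta | 5.0 mM | 1 mol% |  | 1.0 h |
| alpha | 80 mM | 1 mol% |  | 1.0 h |
| theta | 20 mM | 1 mol% |  | 1.0 h |
| zeta | 6.0 mM | 1 mol% |  | 1.0 h |

- spring (time / min: target / %): 5.00: 51; 10.0: 62; 15.0: 68; 20.0: 71; 25.0: 67; 30.0: 74; 40.0: 71

(standard deviation of a reading: 2 percentage points)

- a species is counted by the substrate in it: one ended chains B counts as two
- amounts and yields of target count crystals too
- given per volume of solution although it is solid: crystals
- at the start none of coupling partner is dissolved
- the analysis behind the earlier runs scatters by 2 percentage points, standard deviation
- on the list of suspects stand: 2 second chain carrier -> ended chains A; substrate + second chain carrier -> released group + first chain carrier; coupling partner + first chain carrier <-> target + second chain carrier; crystals <-> target; 2 first chain carrier -> ended chains B; initiator -> 2 initiating radical; substrate + initiating radical -> capped initiator + first chain carrier; substrate -> decomposition product; gas <-> coupling partner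
- no earlier run changes the charge of initiator; that part of a forecast is a guess

Read the spring run first: its readings of target stand flat, within their scatter of 2 percentage points, from 20.0 min on, at a mean of 70.8% over the last 4 readings. Take this as a chain that stops when its initiator dies, with the substrate still there. Treat substrate loss as pseudo-first-order, at a rate following the square root of live initiator. The bench rule is then a chain budget, the natural logarithm of substrate charged over substrate unconverted at the plateau:

chain budget, spring = 1.23, on 0.300 mM of initiator

chain budget, any flask with this gas = spring budget × square root of (initiator charge in mM / spring charge)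

The square root is a guess, since no run tests it. Take each flask to stand on its plateau by 1.0 h, as the spring readings were flat from 20.0 min, and the rule gives:

beta 39.5%, zeta 42.3%, theta 63.3%, delta 75.8%, alpha 86.6%

Now find the border. The spring run tests the supply of dissolved gas at one opening demand, its own. Take the ratio:

opening demand / spring demand = (substrate / spring substrate) × square root of (initiator / spring initiator)

This gives theta 0.816, delta 2.31 and alpha 6.53. Beyond a ratio of 1 the rule is untested, so read the figures for delta and alpha as unsure, and any lead of alpha over delta at 6.0 min as well.

The forecast, holding that “Chain rate should scale as the square root of initiation”, gave alpha > delta > theta > zeta > beta at 1.0 h and alpha > delta > theta > zeta > beta at 6.0 min, with 78% first and 50% last, which is lower than this reckoning for alpha and higher for beta.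

The flasks give alpha > delta > theta > zeta > beta at 1.0 h and delta > alpha > theta > zeta > beta at 6.0 min, with 77.4% first and 42.5% last.

    2 second chain carrier → ended chains A (k = 2.90 × 10⁶ M⁻¹ s⁻¹)
    substrate + second chain carrier → released group + first chain carrier (k = 4400 M⁻¹ s⁻¹)
    coupling partner + first chain carrier ⇌ target + second chain carrier (K = 4.70, k = 1.70 × 10⁵ M⁻¹ s⁻¹)
    crystals ⇌ target, rate k4*(cs4 - [target]) while solid is left; crystals form when [target] > cs4 (solubility = 5.10 mM, k = 0.0890 s⁻¹)
    2 first chain carrier → ended chains B (k = 2.70 × 10⁶ M⁻¹ s⁻¹)
    initiator → 2 initiating radical (k = 0.00480 s⁻¹)
    substrate + initiating radical → capped initiator + first chain carrier (k = 3.70 × 10⁵ M⁻¹ s⁻¹)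
    substrate → decomposition product (k = 1.10 × 10⁻⁶ s⁻¹)
    gas ⇌ coupling partner, rate k9*(csat - [coupling partner]) (kL = 0.0150 s⁻¹)

Below the border, beta's reckoned 39.5% stands beside 42.5%, and beta ends with 57% of its substrate left and 0% of its initiator. Past the border, alpha ends at 77.4%, under its reckoned 86.6%, and at 6.0 min it reads 48.2% against 53.2% for delta. Take the neighbour, beta's recipe at 3.0 mM of substrate, which holds 0.0300 mM of initiator. Its budget gives 32.2%, and that flask ends with target at 35.2%.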